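The pitfall is to see the charge of Z stand above that of D and conclude that D can go over to E whole.

common to all: Z 46.2 mM; L 3.1 mM
- amber: D 59 mM; temperature 85 °C; run made earlier
- red: D 92 mM; temperature 115 °C; run made earlier
- winter: D 42 mM; temperature 140 °C; time 30 h
- midnight: D 42 mM; temperature 90 °C; time 30 h
- dawn: D 42 mM; temperature 115 °C; time 30 h

| run | time / h | J / % | D / % | E / % | X / % |
|---|---|---|---|---|---|
| amber | 1.33 | 3 | 80 | 15 | 1 |
| amber | 3.00 | 6 | 61 | 34 | 0 |
| amber | 8.00 | 10 | 30 | 61 | 0 |
| amber | 20.0 | 11 | 31 | 62 | 0 |
| red | 1.33 | 1 | 53 | 44 | 1 |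
| red | 3.00 | 1 | 53 | 47 | 4 |
| red | 4.00 | 2 | 53 | 46 | 0 |
| red | 6.00 | 3 | 53 | 50 | 0 |

(scatter of a reading: 1.5 percentage points)

- which of these there is most of at the end, counted by the D in it, winter (D / J / E / X)
- which of these there is most of at the end, counted by the D in it, midnight (D / J / E / X)
- which of these there is most of at the end, counted by the D in it, dawn (D / J / E / X)
- how much there is at the end of the one of these that leads, in percent of the D charged: winter
- how much there is at the end of the one of these that leads, in percent of the D charged: midnight
- how much there is at the end of the one of these that leads, in percent of the D charged: dawn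

Look at what the earlier runs spent. Suppose J is E that has met a second Z, so that each J costs one Z more. Z spent should then equal D reacted plus J. Amber at 8.00 h gives 47.2 mM and red at 6.00 h gives 46.0 mM, against 46.2 mM charged. So Z behaves as the limiting reagent in those runs.

Now assume that Z is spent in the new flasks, and let r be the share of D left. The balance makes the J share 10.0% plus r, and E is what remains. Twice the D charge less the Z charge, over the D charge, gives 90.0%: the E ceiling. E equals the ceiling less twice r, so each point of D left takes two points off E. That is my bound from above.

For a bound from below, I assume that J made per D reacted is a selectivity factor times the ratio of E to D. With little J, the J share is then that factor times ln(1/r) − (1 − r). Amber at 8.00 h reads a factor of 0.198. Amber is the coldest run, so using its factor here is rough.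

Now iterate: put r into the balance, solve the J formula for a new r, and go round again. Starting from none left, r swings through 22.2%, 9.06%, 15.4% and 11.9%. The larger of the last two gives a floor of 59.2%. My reckoning puts E in the lead, between floor and ceiling.

The forecast also has E leading, with 90% for winter, 86% for midnight and 94% for dawn, on the ground that “Z just covers D, so nearly all D should convert”. Its midnight figure lies inside my bracket, its winter figure sits at the ceiling, and its dawn figure stands above it.

The flasks give E at 86.7% in winter, 71.2% at midnight and 80.3% at dawn, and E leads in each. Dawn ends with 4.82% of its D and 0% of its Z. Put that D into the rule: the ceiling less twice the D left gives 80.4%, which matches dawn's E.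

    Z + E → J (k = 0.00118 M⁻¹ s⁻¹, Ea = 69.0 kJ mol⁻¹)
    2 G → Q (k = 8.70 × 10⁷ M⁻¹ s⁻¹, Ea = 17.0 kJ mol⁻¹)
    D + G ⇌ X (K = 5.10 × 10⁵ M⁻¹, k = 6780 M⁻¹ s⁻¹, Ea = 45.0 kJ mol⁻¹, ΔH = −34.0 kJ mol⁻¹)
    L → 2 G (k = 3.32 × 10⁻⁶ s⁻¹, Ea = 118 kJ mol⁻¹)
    Z + X → E + G (k = 14800 M⁻¹ s⁻¹, Ea = 46.0 kJ mol⁻¹)
    (constants at 90 °C)

A neighbour of dawn charged with 1.9 mM of L keeps the D and Z charges, so its ceiling stays 90.0%. Its 6.86% of D left then gives 76.3%, and the computed E is 76.3%.

The data were generated by integration for an exercise, noise included.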